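**Retrosynthetic overview**

1. Ring locants used throughout: C1 = C(OH)(CH2OBz), C2 and C3 = CHOAc, C4=C5, C6 = CHOBz. The four acyl groups go on last: Bz on CH2OH and C6–OH, Ac on C2–OH and C3–OH, with the tertiary C1–OH left free.
2. The cis C1–OH/C6–O glycol is read as the osmylation product of a C1=C6 alkene. This leaves a cyclohexa-1,3-diene (C4=C5–C6=C1) carrying a trans C2,C3-diether and a C1–CH2OH arm.
3. Enabling feature: the trans-dioxygenated two-carbon unit C2–C3 sits between C1 and C4, the two ends of that four-carbon diene. The six-membered ring is therefore the [4+2] adduct of an (E)-enediol diether with C4–C5–C6–C1. Raising CH2OBz to CO2Me makes the diene electron-poor, and a temporary O–C(=O) bridge from C4 to C1 turns it into methyl 2-pyrone-3-carboxylate.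
4. Key disconnection: C3–C4 and C2–C1 together, by a catalytic enantioselective inverse-electron-demand Diels–Alder reaction. The catalyst sets C2 and C3, and the C2 ether later relays to C1 and C6 in a single osmylation.
5. Ring order: the pyrone ring is bought. The carbocycle is the only ring made (step 2, as a 2-oxabicyclo[2.2.2]octene). The lactone bridge leaves as CO2 (step 3).

Key step: step 2

Assumption: the (S,S) ligand is written for the sense of induction expected from the chelate model; both ligand enantiomers are commercial, and the antipode would be used, with nothing else changed, if the model pointed the other way. (PMB = 4-methoxybenzyl, Bz = benzoyl.)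

**Step 1**
Reactants: 1 (E)-1,2-bis(4,4,5,5-tetramethyl-1,3,2-dioxaborolan-2-yl)ethene; 2 4-methoxybenzyl alcohol
Product: 3 (E)-1,2-bis[(4-methoxybenzyl)oxy]ethene
Conditions: Cu(OAc)2 (4.4 equiv), Et3N, excess 2, 4 Å MS, CH2Cl2, rt
Reagents that add atoms: none
Why: Chan–Lam-type oxidative C–O coupling of an alkenyl pinacol boronate with an alcohol proceeds with retention of alkene geometry, so the E geometry bought with 1 should pass into both enol ether bonds of 3, while Et3N buffers against protodeboronation and enol ether hydrolysis.

**Step 2**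
Reactants: 3 (E)-1,2-bis[(4-methoxybenzyl)oxy]ethene; 4 methyl 2-oxo-2H-pyran-3-carboxylate
Product: 5 methyl (1R,4S,7R,8R)-7,8-bis[(4-methoxybenzyl)oxy]-3-oxo-2-oxabicyclo[2.2.2]oct-5-ene-4-carboxylate (C8 ether endo, syn to C5=C6; C7 ether exo, syn to the lactone bridge)
Conditions: Cu(OTf)2 (10 mol %), (S,S)-t-Bu-BOX (11 mol %), 4 Å MS, CH2Cl2, −40 to −20 °C
Reagents that add atoms: none
Why: The Cu(OTf)2–bis(oxazoline) complex chelates the lactone and ester carbonyls of 4, lowers the LUMO of the pyrone diene (C3=C4–C5=C6) and lets the very electron-rich alkene of 3 add across C6 and C3 in a concerted, asynchronous, suprafacial inverse-electron-demand Diels–Alder reaction in which bonding at C6 runs ahead. The closest known reaction type is the bis(oxazoline)–copper or lanthanide catalysed enantioselective cycloaddition of 3-alkoxycarbonyl-2-pyrones with acyclic alkyl enol ethers, applied here to an enediol diether. One carbocycle is closed by an intermolecular [4π+2π] cycloaddition, both new σ-bonds forming on one face of each partner, and the pyrone ring becomes the lactone bridge of the 2-oxabicyclo[2.2.2]octene. C7 and C8 (later C3 and C2) should come out trans because the E geometry of 3 is transferred suprafacially; their absolute configuration, and that of the bridgeheads C1 and C4, follows from the pyrone face left open by the tert-butyl groups of the ligand together with the endo placement of the C8 ether, where the developing oxocarbenium character is stabilised as with simple vinyl ethers. The step needs face selectivity (ligand), orientation selectivity (the C2h-symmetric alkene has no regiochemistry, but its two orientations give diastereomeric lactones that would end as opposite enantiomers of the diene, so 5 is freed from the minor one here by chromatography or crystallisation) and stereospecificity (low temperature and a weakly polar solvent disfavour a long-lived zwitterion that could rotate).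

**Step 3**
Reactants: 5 methyl (1R,4S,7R,8R)-7,8-bis[(4-methoxybenzyl)oxy]-3-oxo-2-oxabicyclo[2.2.2]oct-5-ene-4-carboxylate
Product: 6 methyl (5R,6R)-5,6-bis[(4-methoxybenzyl)oxy]cyclohexa-1,3-diene-1-carboxylate
Conditions: toluene (dilute), BHT (cat.), base-washed glassware, 100 °C
Reagents that add atoms: none
Why: Retro-Diels–Alder extrusion of CO2 is the normal thermal fate of pyrone adducts; it erases only the two bridgehead centres and leaves the two ether-bearing centres untouched, and the poor leaving-group ability of PMB ethers under acid- and base-free conditions should hold back aromatisation.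

**Step 4**
Reactants: 6 methyl (5R,6R)-5,6-bis[(4-methoxybenzyl)oxy]cyclohexa-1,3-diene-1-carboxylate
Product: 7 [(5R,6R)-5,6-bis[(4-methoxybenzyl)oxy]cyclohexa-1,3-dien-1-yl]methanol
Conditions: i-Bu2AlH (2.5 equiv), CH2Cl2, −78 °C
Reagents that add atoms: none
Why: 1,2-Reduction of a conjugated ester to the allylic alcohol with i-Bu2AlH removes the activating oxidation level, touches neither the ethers nor the diene, and affects no stereocentre.

**Step 5**
Reactants: 7 [(5R,6R)-5,6-bis[(4-methoxybenzyl)oxy]cyclohexa-1,3-dien-1-yl]methanol
Product: 9 (1S,2S,3R,6S)-1-(hydroxymethyl)-2,3-bis[(4-methoxybenzyl)oxy]cyclohex-4-ene-1,6-diol, via osmate ester TMEDA chelate 8 (not isolated)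
Conditions: OsO4 (1.05 equiv), TMEDA (1.1 equiv), CH2Cl2, −78 °C; then aq. Na2SO3, THF, reflux
Reagents that add atoms: osmium tetroxide, O=[Os](=O)(=O)=O
Why: In this hydrogen-bond-directed (Donohoe-type) dihydroxylation the OsO4·TMEDA complex should be steered by the only OH group, the C1–CH2OH arm, to the adjacent and more substituted C1=C6 bond rather than to C4=C5; the suprafacial [3+2] addition makes C1–O and C6–O cis, and attack opposite to the neighbouring C2 ether sets both new centres relative to C2.

**Step 6**
Reactants: 9 (1S,2S,3R,6S)-1-(hydroxymethyl)-2,3-bis[(4-methoxybenzyl)oxy]cyclohex-4-ene-1,6-diol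
Product: 10 [(1S,2S,3R,6S)-6-(benzoyloxy)-1-hydroxy-2,3-bis[(4-methoxybenzyl)oxy]cyclohex-4-en-1-yl]methyl benzoate
Conditions: BzCl (2.3 equiv), pyridine, CH2Cl2, 0 °C to rt
Reagents that add atoms: benzoyl chloride, O=C(Cl)c1ccccc1
Why: Rate-controlled O-acylation should take the primary and the secondary allylic hydroxyl groups and leave the hindered tertiary C1–OH free, with no stereocentre involved.

**Step 7**
Reactants: 10 [(1S,2S,3R,6S)-6-(benzoyloxy)-1-hydroxy-2,3-bis[(4-methoxybenzyl)oxy]cyclohex-4-en-1-yl]methyl benzoate
Product: 11 [(1R,2S,3R,6S)-6-(benzoyloxy)-1,2,3-trihydroxycyclohex-4-en-1-yl]methyl benzoate (same spatial arrangement as 10; the C1 descriptor changes by priority only)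
Conditions: DDQ (2.6 equiv), CH2Cl2, aq. pH 7 buffer, 0 °C to rt
Reagents that add atoms: none
Why: Oxidative PMB ether cleavage with DDQ goes through the benzylic oxocarbenium ion, which water hydrolyses; it is near neutral, so the benzoates should neither be cleaved nor migrate, and the C–O bonds at C2 and C3 are not broken.

**Step 8**
Reactants: 11 [(1R,2S,3R,6S)-6-(benzoyloxy)-1,2,3-trihydroxycyclohex-4-en-1-yl]methyl benzoate
Product: 12 [(1S,2S,3R,6S)-2,3-diacetoxy-6-(benzoyloxy)-1-hydroxycyclohex-4-en-1-yl]methyl benzoate
Conditions: Ac2O (2.5 equiv), pyridine, DMAP (cat.), CH2Cl2, 0 °C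
Reagents that add atoms: acetic anhydride, CC(=O)OC(C)=O
Why: Standard O-acetylation should take the two secondary hydroxyl groups, while the tertiary C1–OH, flanked by three acyloxy-bearing carbons, stays free at low temperature with limited reagent.

**Compound list**

1 | (E)-1,2-bis(4,4,5,5-tetramethyl-1,3,2-dioxaborolan-2-yl)ethene | CC1(C)OB(/C=C/B2OC(C)(C)C(C)(C)O2)OC1(C)C | starting material
2 | 4-methoxybenzyl alcohol | COc1ccc(CO)cc1 | starting material
3 | (E)-1,2-bis[(4-methoxybenzyl)oxy]ethene | COc1ccc(CO/C=C/OCc2ccc(OC)cc2)cc1 | intermediate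
4 | methyl 2-oxo-2H-pyran-3-carboxylate | COC(=O)C1=CC=COC1=O | starting material
5 | methyl (1R,4S,7R,8R)-7,8-bis[(4-methoxybenzyl)oxy]-3-oxo-2-oxabicyclo[2.2.2]oct-5-ene-4-carboxylate | COc1ccc(CO[C@@H]2[C@H]3C=C[C@](C(=O)OC)(C(=O)O3)[C@H]2OCc2ccc(OC)cc2)cc1 | intermediate
6 | methyl (5R,6R)-5,6-bis[(4-methoxybenzyl)oxy]cyclohexa-1,3-diene-1-carboxylate | COc1ccc(CO[C@@H]2C=CC=C(C(=O)OC)[C@H]2OCc2ccc(OC)cc2)cc1 | intermediate
7 | [(5R,6R)-5,6-bis[(4-methoxybenzyl)oxy]cyclohexa-1,3-dien-1-yl]methanol | COc1ccc(CO[C@@H]2C=CC=C(CO)[C@H]2OCc2ccc(OC)cc2)cc1 | intermediate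
8 | cyclic C1,C6-osmate ester of 9 (dioxo, hexavalent osmium) chelated by TMEDA | COc1ccc(CO[C@@H]2C=C[C@@H]3O[Os-2]4(=O)(=O)(O[C@]3(CO)[C@H]2OCc2ccc(OC)cc2)[N+](C)(C)CC[N+]4(C)C)cc1 | intermediate
9 | (1S,2S,3R,6S)-1-(hydroxymethyl)-2,3-bis[(4-methoxybenzyl)oxy]cyclohex-4-ene-1,6-diol | COc1ccc(CO[C@@H]2C=C[C@H](O)[C@@](O)(CO)[C@H]2OCc2ccc(OC)cc2)cc1 | intermediate
10 | [(1S,2S,3R,6S)-6-(benzoyloxy)-1-hydroxy-2,3-bis[(4-methoxybenzyl)oxy]cyclohex-4-en-1-yl]methyl benzoate | COc1ccc(CO[C@@H]2C=C[C@H](OC(=O)c3ccccc3)[C@@](O)(COC(=O)c3ccccc3)[C@H]2OCc2ccc(OC)cc2)cc1 | intermediate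
11 | [(1R,2S,3R,6S)-6-(benzoyloxy)-1,2,3-trihydroxycyclohex-4-en-1-yl]methyl benzoate | O[C@@H]1C=C[C@H](OC(=O)c2ccccc2)[C@@](O)(COC(=O)c2ccccc2)[C@H]1O | intermediate
12 | [(1S,2S,3R,6S)-2,3-diacetoxy-6-(benzoyloxy)-1-hydroxycyclohex-4-en-1-yl]methyl benzoate | CC(=O)O[C@@H]1C=C[C@H](OC(=O)c2ccccc2)[C@@](O)(COC(=O)c2ccccc2)[C@H]1OC(C)=O | target

**Total step count:** 8.
**Longest linear sequence:** 8 steps (1 → 3 → 5 → 6 → 7 → 9 → 10 → 11 → 12).

**Steps most likely to fail**

**Step 2.**
- What may go wrong: the cycloaddition may be slow for a 1,2-disubstituted enediol ether. It may slip into a stepwise zwitterionic path with bond rotation, which loses the trans relation. It may also discriminate poorly between the two orientations of the alkene or the two pyrone faces.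
- Fallback: replace the chiral catalyst by a covalent auxiliary that is removed at no extra cost.
  - It sets out from 3. This is combined with the pantolactone ester of 2-oxo-2H-pyran-3-carboxylic acid F1, made by Steglich esterification of the commercial acid with pantolactone (the enantiomer giving the ring configuration of 5).
  - Eu(hfc)3 catalysis should give the auxiliary-bearing bicyclic lactone F2. Every stereochemical leak now shows up as a separable diastereomer, and F2 is purified by crystallisation.
  - Thermolysis as in step 3 gives the auxiliary diene ester F3. LiAlH4 in Et2O at low temperature reduces the ester and releases the auxiliary, so the route is rejoined at 7.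

**Step 5.**
- What may go wrong: osmylation may occur at the less hindered C4=C5 bond, or facial discrimination may be poor because the C3 ether also shields the lower face.
- Fallback: build the cis glycol in two stereospecific events instead of one.
  - It sets out from 7. Hydroxyl-directed epoxidation (VO(acac)2, t-BuOOH) can only reach the allylic C1=C6 bond and should give the epoxy alcohol F4, with the oxygen anti to the C2 ether.
  - This vinyl epoxide is opened with Pd(PPh3)4 under CO2. Ionisation occurs with inversion, and intramolecular return of the carbonate oxygen to C6 occurs with a second inversion. The result is net retention and the cis-fused cyclic carbonate F5.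
  - K2CO3 in MeOH then returns to 9.

**Step 1.**
- What may go wrong: protodeboronation or hydrolysis of the mono-coupled alkoxyvinyl boronate may outrun the second C–O coupling.
- Fallback: reverse the polarity of the coupling, using a vinyl halide and an alkoxide in place of vinylboron and an oxidant.
  - It sets out from 2. Ullmann-type vinylation with commercial (E)-1,2-diiodoethene (CuI, 3,4,7,8-tetramethyl-1,10-phenanthroline, Cs2CO3, toluene) is run in two stages.
  - The first stage gives (E)-2-iodovinyl 4-methoxybenzyl ether F6. The second uses more 2 at higher temperature and arrives at 3. Both couplings proceed with retention of geometry.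

**Further compounds**

F1 | step 2 | 4,4-dimethyl-2-oxooxolan-3-yl 2-oxo-2H-pyran-3-carboxylate (one enantiomer; the SMILES of F1–F3 omit the stereocentre of pantolactone) | O=C(OC1C(=O)OCC1(C)C)C1=CC=COC1=O
F2 | step 2 | pantolactone ester analogue of 5 (same ring configuration) | COc1ccc(CO[C@@H]2[C@H]3C=C[C@](C(=O)OC4C(=O)OCC4(C)C)(C(=O)O3)[C@H]2OCc2ccc(OC)cc2)cc1
F3 | step 2 | pantolactone ester analogue of 6 | COc1ccc(CO[C@@H]2C=CC=C(C(=O)OC3C(=O)OCC3(C)C)[C@H]2OCc2ccc(OC)cc2)cc1
F4 | step 5 | C1,C6-epoxide of 7, oxygen anti to the C2 ether | COc1ccc(CO[C@@H]2C=C[C@@H]3O[C@]3(CO)[C@H]2OCc2ccc(OC)cc2)cc1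
F5 | step 5 | C1,C6-cyclic carbonate of 9 | COc1ccc(CO[C@@H]2C=C[C@@H]3OC(=O)O[C@]3(CO)[C@H]2OCc2ccc(OC)cc2)cc1
F6 | step 1 | (E)-2-iodovinyl 4-methoxybenzyl ether | COc1ccc(CO/C=C/I)cc1
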